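**Strategy.** Each end ring is cut at its C1–C6 bond (carotenoid numbering; C1'–C6' in ring B). The key step exploits the gem-dimethyl carbon C1 beside the stereogenic C2 and the C5=C6 olefin, which is read as a β-keto ester (C5 ketone, C6 α-carbon, C7 ester carbon). One SnCl4-promoted cation–olefin cyclization closes the six-membered ring and makes this bond from an acyclic keto ester whose isopropenyl group becomes the C1 cation; its C2 centre, carrying a spectator allyl arm, is taken intact from (R)- or (S)-limonene. Cross-metathesis then turns the allyl arms into the prenyl and diol side chains, and C15 + C10 + C15 Wittig couplings assemble the polyene.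

Key step: step 5

Remark: the target is read as the all-E (2R,2'S) compound (ring A: prenyl at C2, R; ring B: diol side chain at C2', S); commercial limonene enantiomers of high enantiomeric purity supply both centres, and step 19 repeats the key step in the mirror-image series.

**Ring A series**

Step 1
Reactants: 1 (R)-(+)-limonene
Product: 2 (4R)-1-methyl-4-(prop-1-en-2-yl)-7-oxabicyclo[4.1.0]heptane (limonene 1,2-oxide; cis/trans mixture at the epoxide)
Conditions: mCPBA (1.0 equiv), CH2Cl2, 0 °C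
Reagents that add atoms: meta-chloroperoxybenzoic acid, O=C(OO)c1cccc(Cl)c1
Why: Prilezhaev epoxidation, in which the electrophilic peracid should take the trisubstituted ring olefin well ahead of the 1,1-disubstituted isopropenyl group; the epoxide diastereomers converge in step 2.

Step 2
Reactants: 2 (4R)-limonene 1,2-oxide
Product: 4 (3R)-6-oxo-3-(prop-1-en-2-yl)heptanal, via glycol 3 (not isolated)
Conditions: H5IO6 (1.2 equiv), THF/H2O, 0 °C → rt
Reagents that add atoms: water, O
Why: Acid-catalysed epoxide hydrolysis followed by Malaprade glycol cleavage should open the ring between the two oxygenated carbons; the stereocentre is β to the new aldehyde and cannot epimerise.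

Step 3
Reactants: 4 (3R)-6-oxo-3-(prop-1-en-2-yl)heptanal
Product: 5 (5R)-5-(prop-1-en-2-yl)oct-7-en-2-one
Conditions: Ph3PCH3Br, KN(SiMe3)2 (1.0 equiv ylide), THF, −78 → 0 °C
Reagents that add atoms: methyltriphenylphosphonium bromide, C[P+](c1ccccc1)(c1ccccc1)c1ccccc1.[Br-]
Why: Wittig methylenation, in which one equivalent of the non-stabilised ylide at −78 °C should react with the aldehyde much faster than with the methyl ketone, turning CH2CHO into the allyl arm.

Step 4
Reactants: 5 (5R)-5-(prop-1-en-2-yl)oct-7-en-2-one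
Product: 6 methyl (6R)-7-methyl-3-oxo-6-(prop-2-enyl)oct-7-enoate
Conditions: NaH (2.2 equiv), (MeO)2CO (5 equiv), THF, reflux; then AcOH
Reagents that add atoms: dimethyl carbonate, COC(=O)OC
Why: Claisen-type carbomethoxylation of the methyl ketone should occur at the methyl terminus, because the reversible acylation is drained into the unhindered, doubly stabilised β-keto ester enolate; the stereocentre is not acidic.

Step 5
Reactants: 6 methyl (6R)-7-methyl-3-oxo-6-(prop-2-enyl)oct-7-enoate
Product: 7 methyl (1S,3R)-2,2-dimethyl-6-oxo-3-(prop-2-enyl)cyclohexane-1-carboxylate (cis; in equilibrium with its enol)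
Conditions: SnCl4 (2 equiv), moist CH2Cl2, 0 °C → rt
Reagents that add atoms: none
Why: SnCl4 binds the β-keto ester of 6 as a six-membered chelate, which raises the enol content and liberates a strong Brønsted acid that protonates the 1,1-disubstituted C7=C8 olefin at C8 (Markovnikov); the tertiary C7 cation (future C1) is captured by the tin-bound enol carbon C2 (future C6), forming the C1–C6 bond. The closest known reaction type is the SnCl4-promoted cation–olefin cyclization of alkenyl β-keto esters (prenylated acetoacetates to 2-carbomethoxy-3,3-dimethylcyclohexanones). The single six-membered ring closes in a 6-(enolendo) mode, the enol C=C lying inside the new ring and attacking a trigonal cationic carbon through a chair with the allyl group equatorial. The new ester-bearing stereocentre is under thermodynamic control (epimerisable through the enol, cis-diequatorial 1S,3R favoured) and is erased in step 6, while the allyl-bearing centre is carried over unchanged from 6. The step needs ionisation of the isopropenyl olefin only, which the tertiary-versus-secondary cation stability secures; C- rather than O-capture, which the tin chelate and the acid-reversibility of O-alkylation favour; and no 1,2-hydride shift from the allyl-bearing carbon, which fast intramolecular capture at low temperature should suppress.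

Step 6
Reactants: 7 methyl (1S,3R)-2,2-dimethyl-6-oxo-3-(prop-2-enyl)cyclohexane-1-carboxylate
Product: 8 methyl (5R)-6,6-dimethyl-5-(prop-2-enyl)-2-(trifluoromethylsulfonyloxy)cyclohex-1-ene-1-carboxylate
Conditions: NaH, Et2O, 0 °C; then Tf2O, 0 °C
Reagents that add atoms: trifluoromethanesulfonic anhydride, O=S(=O)(OS(=O)(=O)C(F)(F)F)C(F)(F)F
Why: O-sulfonylation of the sodium enolate (enol triflate formation) should give the tetrasubstituted vinyl triflate, which removes the ester stereocentre and fixes the olefin at C5=C6.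

Step 7
Reactants: 8 enol triflate
Product: 9 methyl (5R)-2,6,6-trimethyl-5-(prop-2-enyl)cyclohex-1-ene-1-carboxylate
Conditions: Me2CuLi (from MeLi and CuI), Et2O, −40 → 0 °C
Reagents that add atoms: lithium dimethylcuprate (made in the flask from MeLi and CuI), [Li+].C[Cu-]C
Why: Gilman cuprate addition–elimination on the β-triflyloxy enoate should replace triflate by methyl with the olefin position retained; the hindered ester and the allyl arm are inert at low temperature.

Step 8
Reactants: 9 methyl (5R)-2,6,6-trimethyl-5-(prop-2-enyl)cyclohex-1-ene-1-carboxylate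
Product: 10 [(5R)-2,6,6-trimethyl-5-(prop-2-enyl)cyclohex-1-en-1-yl]methanol
Conditions: i-Bu2AlH (2.5 equiv), CH2Cl2, −78 → 0 °C; aq. potassium sodium tartrate
Reagents that add atoms: none
Why: 1,2-Reduction of the conjugated ester by i-Bu2AlH should give the allylic alcohol cleanly, since no other reducible group is present.

Step 9
Reactants: 10 allylic alcohol
Product: 11 (5R)-2,6,6-trimethyl-5-(prop-2-enyl)cyclohex-1-ene-1-carbaldehyde
Conditions: Dess–Martin periodinane (1.2 equiv), CH2Cl2, 0 °C → rt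
Reagents that add atoms: none
Why: Dess–Martin oxidation of the primary allylic alcohol should stop at the conjugated aldehyde and leave the terminal olefin and the stereocentre alone.

Step 10
Reactants: 11 (5R)-2,6,6-trimethyl-5-(prop-2-enyl)cyclohex-1-ene-1-carbaldehyde
Product: 12 (5R)-2,6,6-trimethyl-5-(3-methylbut-2-enyl)cyclohex-1-ene-1-carbaldehyde
Conditions: second-generation Grubbs catalyst (H2IMes)(PCy3)Cl2Ru=CHPh (5 mol %), 2-methylbut-2-ene (excess)/CH2Cl2, 40 °C
Reagents that add atoms: 2-methylbut-2-ene, CC=C(C)C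
Why: Olefin cross-metathesis should exchange the terminal methylene of the allyl arm for an isopropylidene group (prenyl); the tetrasubstituted enal olefin cannot engage the ruthenium carbene.

Step 11
Reactants: 12 prenyl aldehyde; 13 ethyl (E)-4-(diethoxyphosphoryl)-3-methylbut-2-enoate
Product: 14 ethyl (2E,4E)-3-methyl-5-[(5R)-2,6,6-trimethyl-5-(3-methylbut-2-enyl)cyclohex-1-en-1-yl]penta-2,4-dienoate
Conditions: NaH, THF, 0 °C → rt
Reagents that add atoms: none
Why: Horner–Wadsworth–Emmons olefination with the vinylogous phosphonate anion should give the (2E,4E)-dienoate, the stabilised anion delivering the trans C7=C8 bond on the non-enolisable aldehyde.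

Step 12
Reactants: 14 C15 ester
Product: 15 (2E,4E)-3-methyl-5-[(5R)-2,6,6-trimethyl-5-(3-methylbut-2-enyl)cyclohex-1-en-1-yl]penta-2,4-dien-1-ol
Conditions: i-Bu2AlH (2.5 equiv), CH2Cl2, −78 °C; aq. potassium sodium tartrate
Reagents that add atoms: none
Why: 1,2-Reduction of the dienoate by i-Bu2AlH should give the trienylic alcohol without conjugate reduction.

Step 13
Reactants: 15 C15 alcohol
Product: 16 [(2E,4E)-3-methyl-5-[(5R)-2,6,6-trimethyl-5-(3-methylbut-2-enyl)cyclohex-1-en-1-yl]penta-2,4-dienyl]triphenylphosphonium bromide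
Conditions: PPh3·HBr (1.05 equiv), MeOH, 0 °C → rt
Reagents that add atoms: triphenylphosphine hydrobromide, [PH+](c1ccccc1)(c1ccccc1)c1ccccc1.[Br-]
Why: SN1-type phosphonium salt formation: the trienylic alcohol ionises to a delocalised cation that PPh3 captures at the primary terminus, giving the thermodynamic all-E salt; the prenyl olefin is not protonated by this weak acid.

Step 14
Reactants: 16 ring A C15 phosphonium bromide; 17 (2E,4E,6E)-2,7-dimethylocta-2,4,6-trienedial
Product: 20 (2E,4E,6E,8E,10E,12E)-2,7,11-trimethyl-13-[(5R)-2,6,6-trimethyl-5-(3-methylbut-2-enyl)cyclohex-1-en-1-yl]trideca-2,4,6,8,10,12-hexaenal, via ylide 18 (not isolated), via 11Z-aldehyde 19 (not isolated)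
Conditions: 17 (3 equiv), NaOMe (1.1 equiv, slow addition), CH2Cl2/MeOH, 0 °C → rt; then heptane, 80 °C
Reagents that add atoms: none
Why: Wittig olefination: with a threefold excess of dialdehyde and slow base addition the ylide should condense once only, and the hindered 11Z isomer formed alongside is equilibrated thermally to the all-E aldehyde.

**Ring B series**

Step 15
Reactants: 21 (S)-(−)-limonene
Product: 22 (4S)-1-methyl-4-(prop-1-en-2-yl)-7-oxabicyclo[4.1.0]heptane (cis/trans mixture at the epoxide)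
Conditions: mCPBA (1.0 equiv), CH2Cl2, 0 °C
Reagents that add atoms: meta-chloroperoxybenzoic acid, O=C(OO)c1cccc(Cl)c1
Why: Prilezhaev epoxidation, selective for the trisubstituted ring olefin as in step 1.

Step 16
Reactants: 22 (4S)-limonene 1,2-oxide
Product: 24 (3S)-6-oxo-3-(prop-1-en-2-yl)heptanal, via glycol 23 (not isolated)
Conditions: H5IO6 (1.2 equiv), THF/H2O, 0 °C → rt
Reagents that add atoms: water, O
Why: Epoxide hydrolysis and Malaprade glycol cleavage as in step 2, with the stereocentre out of reach of enolisation.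

Step 17
Reactants: 24 (3S)-6-oxo-3-(prop-1-en-2-yl)heptanal
Product: 25 (5S)-5-(prop-1-en-2-yl)oct-7-en-2-one
Conditions: Ph3PCH3Br, KN(SiMe3)2 (1.0 equiv ylide), THF, −78 → 0 °C
Reagents that add atoms: methyltriphenylphosphonium bromide, C[P+](c1ccccc1)(c1ccccc1)c1ccccc1.[Br-]
Why: Aldehyde-selective Wittig methylenation as in step 3.

Step 18
Reactants: 25 (5S)-5-(prop-1-en-2-yl)oct-7-en-2-one
Product: 26 methyl (6S)-7-methyl-3-oxo-6-(prop-2-enyl)oct-7-enoate
Conditions: NaH (2.2 equiv), (MeO)2CO (5 equiv), THF, reflux; then AcOH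
Reagents that add atoms: dimethyl carbonate, COC(=O)OC
Why: Claisen-type carbomethoxylation at the methyl terminus as in step 4.

Step 19
Reactants: 26 methyl (6S)-7-methyl-3-oxo-6-(prop-2-enyl)oct-7-enoate
Product: 27 methyl (1R,3S)-2,2-dimethyl-6-oxo-3-(prop-2-enyl)cyclohexane-1-carboxylate (cis; in equilibrium with its enol)
Conditions: SnCl4 (2 equiv), moist CH2Cl2, 0 °C → rt
Reagents that add atoms: none
Why: The same SnCl4-promoted cation–olefin cyclization terminated by the chelated β-keto ester enol as in step 5, run on the enantiomer, so the C1'–C6' bond forms with the allyl-bearing centre retained and the ester centre set thermodynamically cis.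

Step 20
Reactants: 27 methyl (1R,3S)-2,2-dimethyl-6-oxo-3-(prop-2-enyl)cyclohexane-1-carboxylate
Product: 28 methyl (5S)-6,6-dimethyl-5-(prop-2-enyl)-2-(trifluoromethylsulfonyloxy)cyclohex-1-ene-1-carboxylate
Conditions: NaH, Et2O, 0 °C; then Tf2O, 0 °C
Reagents that add atoms: trifluoromethanesulfonic anhydride, O=S(=O)(OS(=O)(=O)C(F)(F)F)C(F)(F)F
Why: Enol triflate formation by O-sulfonylation of the sodium enolate as in step 6.

Step 21
Reactants: 28 enol triflate
Product: 29 methyl (5S)-2,6,6-trimethyl-5-(prop-2-enyl)cyclohex-1-ene-1-carboxylate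
Conditions: Me2CuLi (from MeLi and CuI), Et2O, −40 → 0 °C
Reagents that add atoms: lithium dimethylcuprate (made in the flask from MeLi and CuI), [Li+].C[Cu-]C
Why: Gilman cuprate addition–elimination as in step 7.

Step 22
Reactants: 29 methyl (5S)-2,6,6-trimethyl-5-(prop-2-enyl)cyclohex-1-ene-1-carboxylate
Product: 30 [(5S)-2,6,6-trimethyl-5-(prop-2-enyl)cyclohex-1-en-1-yl]methanol
Conditions: i-Bu2AlH (2.5 equiv), CH2Cl2, −78 → 0 °C; aq. potassium sodium tartrate
Reagents that add atoms: none
Why: 1,2-Reduction of the conjugated ester by i-Bu2AlH as in step 8.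

Step 23
Reactants: 30 allylic alcohol
Product: 31 (5S)-2,6,6-trimethyl-5-(prop-2-enyl)cyclohex-1-ene-1-carbaldehyde
Conditions: Dess–Martin periodinane (1.2 equiv), CH2Cl2, 0 °C → rt
Reagents that add atoms: none
Why: Dess–Martin oxidation as in step 9.

Step 24
Reactants: 31 (5S)-2,6,6-trimethyl-5-(prop-2-enyl)cyclohex-1-ene-1-carbaldehyde; 32 2-methylidenepropane-1,3-diyl diacetate
Product: 33 (5S)-5-[4-acetoxy-3-(acetoxymethyl)but-2-enyl]-2,6,6-trimethylcyclohex-1-ene-1-carbaldehyde
Conditions: second-generation Hoveyda–Grubbs catalyst (H2IMes)Cl2Ru=CH(C6H4-2-OiPr) (5–10 mol %, in portions), 32 (4 equiv), CH2Cl2, 40 °C, argon sweep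
Reagents that add atoms: none
Why: Olefin cross-metathesis between the monosubstituted allyl arm and the 1,1-disubstituted olefin 32 should give the trisubstituted olefin with loss of ethylene, driven by excess partner and ethylene removal; the two identical CH2OAc groups leave no E/Z question.

Step 25
Reactants: 33 aldehyde diacetate; 13 ethyl (E)-4-(diethoxyphosphoryl)-3-methylbut-2-enoate
Product: 34 ethyl (2E,4E)-5-[(5S)-5-[4-acetoxy-3-(acetoxymethyl)but-2-enyl]-2,6,6-trimethylcyclohex-1-en-1-yl]-3-methylpenta-2,4-dienoate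
Conditions: NaH, THF, 0 °C → rt (anion preformed)
Reagents that add atoms: none
Why: Horner–Wadsworth–Emmons olefination as in step 11; the preformed stabilised anion should not cleave the acetates at or below room temperature.

Step 26
Reactants: 34 C15 ester diacetate
Product: 35 (2E,4E)-5-[(5S)-5-[4-hydroxy-3-(hydroxymethyl)but-2-enyl]-2,6,6-trimethylcyclohex-1-en-1-yl]-3-methylpenta-2,4-dien-1-ol
Conditions: i-Bu2AlH (7 equiv), CH2Cl2/THF, −78 → −20 °C; aq. potassium sodium tartrate
Reagents that add atoms: none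
Why: Exhaustive i-Bu2AlH reduction should convert the dienoate into the primary alcohol and cleave both acetates in the same operation, unveiling the triol.

Step 27
Reactants: 35 C15 triol
Product: 36 [(2E,4E)-5-[(5S)-5-[4-hydroxy-3-(hydroxymethyl)but-2-enyl]-2,6,6-trimethylcyclohex-1-en-1-yl]-3-methylpenta-2,4-dienyl]triphenylphosphonium bromide
Conditions: PPh3·HBr (1.0 equiv), MeOH, 0 °C → rt
Reagents that add atoms: triphenylphosphine hydrobromide, [PH+](c1ccccc1)(c1ccccc1)c1ccccc1.[Br-]
Why: SN1-type phosphonium salt formation should be selective, because only the trienylic alcohol ionises readily to a delocalised cation, whereas the side-chain allylic alcohols would have to form a far less stabilised allyl cation.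

Step 28
Reactants: 36 ring B C15 phosphonium bromide; 20 ring A C25 aldehyde
Product: 39 (all-E,2R,2'S)-2'-[4-hydroxy-3-(hydroxymethyl)but-2-enyl]-2-(3-methylbut-2-enyl)-β,β-carotene (CNP0213288.1), via ylide 37 (not isolated), via 11'Z-isomer 38 (not isolated)
Conditions: 1,2-epoxybutane, EtOH, reflux, dark, argon
Reagents that add atoms: none
Why: Wittig olefination under epoxide-buffered conditions (the epoxide scavenges HBr as the ylide forms) tolerates the free diol, and refluxing ethanol equilibrates the hindered 11'Z isomer to the all-E carotenoid; neither stereocentre is near the reacting sites.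

**Compound list**

1 | (R)-(+)-limonene | CC1=CC[C@@H](CC1)C(C)=C | starting material
2 | (4R)-1-methyl-4-(prop-1-en-2-yl)-7-oxabicyclo[4.1.0]heptane, epoxide cis/trans mixture | CC12OC1C[C@@H](CC2)C(C)=C | intermediate
3 | (4R)-1-methyl-4-(prop-1-en-2-yl)cyclohexane-1,2-diol, diastereomer mixture | CC1(O)C(O)C[C@@H](CC1)C(C)=C | intermediate (not isolated)
4 | (3R)-6-oxo-3-(prop-1-en-2-yl)heptanal | CC(=O)CC[C@H](CC=O)C(C)=C | intermediate
5 | (5R)-5-(prop-1-en-2-yl)oct-7-en-2-one | CC(=O)CC[C@H](CC=C)C(C)=C | intermediate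
6 | methyl (6R)-7-methyl-3-oxo-6-(prop-2-enyl)oct-7-enoate | COC(=O)CC(=O)CC[C@H](CC=C)C(C)=C | intermediate
7 | methyl (1S,3R)-2,2-dimethyl-6-oxo-3-(prop-2-enyl)cyclohexane-1-carboxylate | C=CC[C@H]1CCC(=O)[C@@H](C(=O)OC)C1(C)C | intermediate
8 | methyl (5R)-6,6-dimethyl-5-(prop-2-enyl)-2-(trifluoromethylsulfonyloxy)cyclohex-1-ene-1-carboxylate | C=CC[C@H]1CCC(OS(=O)(=O)C(F)(F)F)=C(C(=O)OC)C1(C)C | intermediate
9 | methyl (5R)-2,6,6-trimethyl-5-(prop-2-enyl)cyclohex-1-ene-1-carboxylate | C=CC[C@H]1CCC(C)=C(C(=O)OC)C1(C)C | intermediate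
10 | [(5R)-2,6,6-trimethyl-5-(prop-2-enyl)cyclohex-1-en-1-yl]methanol | C=CC[C@H]1CCC(C)=C(CO)C1(C)C | intermediate
11 | (5R)-2,6,6-trimethyl-5-(prop-2-enyl)cyclohex-1-ene-1-carbaldehyde | C=CC[C@H]1CCC(C)=C(C=O)C1(C)C | intermediate
12 | (5R)-2,6,6-trimethyl-5-(3-methylbut-2-enyl)cyclohex-1-ene-1-carbaldehyde | CC(C)=CC[C@H]1CCC(C)=C(C=O)C1(C)C | intermediate
13 | ethyl (E)-4-(diethoxyphosphoryl)-3-methylbut-2-enoate | CCOC(=O)/C=C(\C)CP(=O)(OCC)OCC | starting material
14 | ethyl (2E,4E)-3-methyl-5-[(5R)-2,6,6-trimethyl-5-(3-methylbut-2-enyl)cyclohex-1-en-1-yl]penta-2,4-dienoate | CC(C)=CC[C@H]1CCC(C)=C(/C=C/C(C)=C/C(=O)OCC)C1(C)C | intermediate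
15 | (2E,4E)-3-methyl-5-[(5R)-2,6,6-trimethyl-5-(3-methylbut-2-enyl)cyclohex-1-en-1-yl]penta-2,4-dien-1-ol | CC(C)=CC[C@H]1CCC(C)=C(/C=C/C(C)=C/CO)C1(C)C | intermediate
16 | [(2E,4E)-3-methyl-5-[(5R)-2,6,6-trimethyl-5-(3-methylbut-2-enyl)cyclohex-1-en-1-yl]penta-2,4-dienyl]triphenylphosphonium bromide | CC(C)=CC[C@H]1CCC(C)=C(/C=C/C(C)=C/C[P+](c2ccccc2)(c2ccccc2)c2ccccc2)C1(C)C.[Br-] | intermediate
17 | (2E,4E,6E)-2,7-dimethylocta-2,4,6-trienedial | O=C/C(C)=C/C=C/C=C(C)/C=O | starting material
18 | ylide of 16, [(2E,4E)-3-methyl-5-[(5R)-ring A]penta-2,4-dienylidene]triphenylphosphorane | CC(C)=CC[C@H]1CCC(C)=C(/C=C/C(C)=C/C=P(c2ccccc2)(c2ccccc2)c2ccccc2)C1(C)C | intermediate (not isolated)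
19 | (8Z)-isomer of 20 (11Z in carotenoid numbering) | CC(C)=CC[C@H]1CCC(C)=C(/C=C/C(C)=C/C=C\C(C)=C\C=C\C=C(C)\C=O)C1(C)C | intermediate (not isolated)
20 | (2E,4E,6E,8E,10E,12E)-2,7,11-trimethyl-13-[(5R)-2,6,6-trimethyl-5-(3-methylbut-2-enyl)cyclohex-1-en-1-yl]trideca-2,4,6,8,10,12-hexaenal | CC(C)=CC[C@H]1CCC(C)=C(/C=C/C(C)=C/C=C/C(C)=C/C=C/C=C(C)/C=O)C1(C)C | intermediate
21 | (S)-(−)-limonene | CC1=CC[C@H](CC1)C(C)=C | starting material
22 | (4S)-1-methyl-4-(prop-1-en-2-yl)-7-oxabicyclo[4.1.0]heptane, epoxide cis/trans mixture | CC12OC1C[C@H](CC2)C(C)=C | intermediate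
23 | (4S)-1-methyl-4-(prop-1-en-2-yl)cyclohexane-1,2-diol, diastereomer mixture | CC1(O)C(O)C[C@H](CC1)C(C)=C | intermediate (not isolated)
24 | (3S)-6-oxo-3-(prop-1-en-2-yl)heptanal | CC(=O)CC[C@@H](CC=O)C(C)=C | intermediate
25 | (5S)-5-(prop-1-en-2-yl)oct-7-en-2-one | CC(=O)CC[C@@H](CC=C)C(C)=C | intermediate
26 | methyl (6S)-7-methyl-3-oxo-6-(prop-2-enyl)oct-7-enoate | COC(=O)CC(=O)CC[C@@H](CC=C)C(C)=C | intermediate
27 | methyl (1R,3S)-2,2-dimethyl-6-oxo-3-(prop-2-enyl)cyclohexane-1-carboxylate | C=CC[C@@H]1CCC(=O)[C@H](C(=O)OC)C1(C)C | intermediate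
28 | methyl (5S)-6,6-dimethyl-5-(prop-2-enyl)-2-(trifluoromethylsulfonyloxy)cyclohex-1-ene-1-carboxylate | C=CC[C@@H]1CCC(OS(=O)(=O)C(F)(F)F)=C(C(=O)OC)C1(C)C | intermediate
29 | methyl (5S)-2,6,6-trimethyl-5-(prop-2-enyl)cyclohex-1-ene-1-carboxylate | C=CC[C@@H]1CCC(C)=C(C(=O)OC)C1(C)C | intermediate
30 | [(5S)-2,6,6-trimethyl-5-(prop-2-enyl)cyclohex-1-en-1-yl]methanol | C=CC[C@@H]1CCC(C)=C(CO)C1(C)C | intermediate
31 | (5S)-2,6,6-trimethyl-5-(prop-2-enyl)cyclohex-1-ene-1-carbaldehyde | C=CC[C@@H]1CCC(C)=C(C=O)C1(C)C | intermediate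
32 | 2-methylidenepropane-1,3-diyl diacetate | CC(=O)OCC(=C)COC(C)=O | starting material
33 | (5S)-5-[4-acetoxy-3-(acetoxymethyl)but-2-enyl]-2,6,6-trimethylcyclohex-1-ene-1-carbaldehyde | CC(=O)OCC(COC(C)=O)=CC[C@@H]1CCC(C)=C(C=O)C1(C)C | intermediate
34 | ethyl (2E,4E)-5-[(5S)-5-[4-acetoxy-3-(acetoxymethyl)but-2-enyl]-2,6,6-trimethylcyclohex-1-en-1-yl]-3-methylpenta-2,4-dienoate | CC(=O)OCC(COC(C)=O)=CC[C@@H]1CCC(C)=C(/C=C/C(C)=C/C(=O)OCC)C1(C)C | intermediate
35 | (2E,4E)-5-[(5S)-5-[4-hydroxy-3-(hydroxymethyl)but-2-enyl]-2,6,6-trimethylcyclohex-1-en-1-yl]-3-methylpenta-2,4-dien-1-ol | OCC(CO)=CC[C@@H]1CCC(C)=C(/C=C/C(C)=C/CO)C1(C)C | intermediate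
36 | [(2E,4E)-5-[(5S)-5-[4-hydroxy-3-(hydroxymethyl)but-2-enyl]-2,6,6-trimethylcyclohex-1-en-1-yl]-3-methylpenta-2,4-dienyl]triphenylphosphonium bromide | OCC(CO)=CC[C@@H]1CCC(C)=C(/C=C/C(C)=C/C[P+](c2ccccc2)(c2ccccc2)c2ccccc2)C1(C)C.[Br-] | intermediate
37 | ylide of 36, [(2E,4E)-5-[(5S)-ring B]-3-methylpenta-2,4-dienylidene]triphenylphosphorane | OCC(CO)=CC[C@@H]1CCC(C)=C(/C=C/C(C)=C/C=P(c2ccccc2)(c2ccccc2)c2ccccc2)C1(C)C | intermediate (not isolated)
38 | (11'Z)-isomer of 39 | CC(C)=CC[C@H]1CCC(C)=C(/C=C/C(C)=C/C=C/C(C)=C/C=C/C=C(C)/C=C\C=C(C)\C=C\C2=C(C)CC[C@@H](CC=C(CO)CO)C2(C)C)C1(C)C | intermediate (not isolated)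
39 | (all-E,2R,2'S)-2'-[4-hydroxy-3-(hydroxymethyl)but-2-enyl]-2-(3-methylbut-2-enyl)-β,β-carotene | CC(C)=CC[C@H]1CCC(C)=C(/C=C/C(C)=C/C=C/C(C)=C/C=C/C=C(C)/C=C/C=C(C)/C=C/C2=C(C)CC[C@@H](CC=C(CO)CO)C2(C)C)C1(C)C | target

**Count and risks**

Total step count: 28. Longest linear sequence: 15 steps (steps 1–14, then step 28); the ring B branch (steps 15–27) is 13 steps before the convergent last step.

Steps most likely to fail:

1. Step 5 (and its mirror image, step 19). The open tertiary cation may lose the configuration of the adjacent allyl-bearing carbon by 1,2-hydride shift or reversible proton loss, or may be diverted to O-capture. Fallback from 6: the olefin would be activated as a bridged seleniranium ion instead of an open cation. N-(Phenylselanyl)phthalimide with catalytic SnCl4 in CH2Cl2 (−78 → 0 °C) should give, by Markovnikov opening of the seleniranium ion by the enol carbon (selenium-mediated carbocyclization of alkenyl β-keto esters, any O-cyclised enol ether rearranging to the C-cyclised isomer under the acid), the selenide methyl (3R)-2-methyl-6-oxo-2-[(phenylselanyl)methyl]-3-(prop-2-enyl)cyclohexane-1-carboxylate F1. Radical deselenation with Bu3SnH/AIBN in the presence of catalytic PhSeSePh (benzeneselenol as a fast hydrogen donor, to outrun 5-exo closure of the primary radical onto the allyl arm) would turn CH2SePh into the second methyl group and return to 7. The mirror-image detour from 26 through the enantiomeric selenide methyl (3S)-2-methyl-6-oxo-2-[(phenylselanyl)methyl]-3-(prop-2-enyl)cyclohexane-1-carboxylate F2 to 27 would answer step 19.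

2. Step 24. The cross-metathesis may stall: the allylic acetates can chelate the ruthenium carbene, the 1,1-disubstituted partner turns over slowly, and homodimerisation of the allyl arm consumes catalyst. Fallback from 29, which builds the side chain by carbonyl chemistry instead:
 - Lemieux–Johnson cleavage of the allyl arm (OsO4 cat., NaIO4, 2,6-lutidine, dioxane/H2O) would give methyl (5S)-2,6,6-trimethyl-5-(2-oxoethyl)cyclohex-1-ene-1-carboxylate F3.
 - Knoevenagel condensation with dimethyl malonate (TiCl4, pyridine, THF, 0 °C) would give dimethyl 2-[2-[(1S)-3-(methoxycarbonyl)-2,2,4-trimethylcyclohex-3-en-1-yl]ethylidene]propanedioate F4.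
 - Exhaustive i-Bu2AlH reduction at −78 °C would give 2-[2-[(1S)-3-(hydroxymethyl)-2,2,4-trimethylcyclohex-3-en-1-yl]ethylidene]propane-1,3-diol F5.
 - Acetylation of the two unhindered side-chain hydroxyls (Ac2O 2.1 equiv, 2,4,6-collidine, −20 °C), the ring CH2OH being shielded by the flanking gem-dimethyl and methyl groups, would give [2-[2-[(1S)-3-(hydroxymethyl)-2,2,4-trimethylcyclohex-3-en-1-yl]ethylidene]propane-1,3-diyl] diacetate F6.
 - Dess–Martin oxidation then rejoins the route at 33.

3. Step 27. Ionisation may be non-selective, with phosphonium formation or methanolysis also at the two side-chain allylic alcohols. Fallback from 34, which masks the diol with acid-stable silyl ethers before the salt is made: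
 - K2CO3 in EtOH would remove the acetates to give ethyl (2E,4E)-5-[(5S)-5-[4-hydroxy-3-(hydroxymethyl)but-2-enyl]-2,6,6-trimethylcyclohex-1-en-1-yl]-3-methylpenta-2,4-dienoate F7.
 - TBDPSCl/imidazole in DMF would give its bis(tert-butyldiphenylsilyl) ether F8.
 - i-Bu2AlH would give the bis-silylated C15 dienol F9.
 - PPh3·HBr in MeOH would give the bis-silylated C15 triphenylphosphonium bromide F10, the bulky silyl ethers resisting the brief methanolic acid.
 - Wittig coupling with 20 under the conditions of step 28 would give the bis(tert-butyldiphenylsilyl) ether of the target F11.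
 - Bu4NF in THF at 0 °C then gives 39.

**Further compounds**

F1 | step 5 | methyl (3R)-2-methyl-6-oxo-2-[(phenylselanyl)methyl]-3-(prop-2-enyl)cyclohexane-1-carboxylate (epimer mixture at C1 and C2) | C=CC[C@H]1CCC(=O)C(C(=O)OC)C1(C)C[Se]c1ccccc1
F2 | step 19 | methyl (3S)-2-methyl-6-oxo-2-[(phenylselanyl)methyl]-3-(prop-2-enyl)cyclohexane-1-carboxylate (epimer mixture at C1 and C2) | C=CC[C@@H]1CCC(=O)C(C(=O)OC)C1(C)C[Se]c1ccccc1
F3 | step 24 | methyl (5S)-2,6,6-trimethyl-5-(2-oxoethyl)cyclohex-1-ene-1-carboxylate | O=CC[C@@H]1CCC(C)=C(C(=O)OC)C1(C)C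
F4 | step 24 | dimethyl 2-[2-[(1S)-3-(methoxycarbonyl)-2,2,4-trimethylcyclohex-3-en-1-yl]ethylidene]propanedioate | COC(=O)C(C(=O)OC)=CC[C@@H]1CCC(C)=C(C(=O)OC)C1(C)C
F5 | step 24 | 2-[2-[(1S)-3-(hydroxymethyl)-2,2,4-trimethylcyclohex-3-en-1-yl]ethylidene]propane-1,3-diol | OCC(CO)=CC[C@@H]1CCC(C)=C(CO)C1(C)C
F6 | step 24 | [2-[2-[(1S)-3-(hydroxymethyl)-2,2,4-trimethylcyclohex-3-en-1-yl]ethylidene]propane-1,3-diyl] diacetate | CC(=O)OCC(COC(C)=O)=CC[C@@H]1CCC(C)=C(CO)C1(C)C
F7 | step 27 | ethyl (2E,4E)-5-[(5S)-5-[4-hydroxy-3-(hydroxymethyl)but-2-enyl]-2,6,6-trimethylcyclohex-1-en-1-yl]-3-methylpenta-2,4-dienoate | OCC(CO)=CC[C@@H]1CCC(C)=C(/C=C/C(C)=C/C(=O)OCC)C1(C)C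
F8 | step 27 | ethyl (2E,4E)-5-[(5S)-5-[4-(tert-butyldiphenylsilyloxy)-3-(tert-butyldiphenylsilyloxymethyl)but-2-enyl]-2,6,6-trimethylcyclohex-1-en-1-yl]-3-methylpenta-2,4-dienoate | CC(C)(C)[Si](c1ccccc1)(c1ccccc1)OCC(CO[Si](c1ccccc1)(c1ccccc1)C(C)(C)C)=CC[C@@H]1CCC(C)=C(/C=C/C(C)=C/C(=O)OCC)C1(C)C
F9 | step 27 | (2E,4E)-5-[(5S)-5-[4-(tert-butyldiphenylsilyloxy)-3-(tert-butyldiphenylsilyloxymethyl)but-2-enyl]-2,6,6-trimethylcyclohex-1-en-1-yl]-3-methylpenta-2,4-dien-1-ol | CC(C)(C)[Si](c1ccccc1)(c1ccccc1)OCC(CO[Si](c1ccccc1)(c1ccccc1)C(C)(C)C)=CC[C@@H]1CCC(C)=C(/C=C/C(C)=C/CO)C1(C)C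
F10 | step 27 | [(2E,4E)-5-[(5S)-5-[4-(tert-butyldiphenylsilyloxy)-3-(tert-butyldiphenylsilyloxymethyl)but-2-enyl]-2,6,6-trimethylcyclohex-1-en-1-yl]-3-methylpenta-2,4-dienyl]triphenylphosphonium bromide | CC(C)(C)[Si](c1ccccc1)(c1ccccc1)OCC(CO[Si](c1ccccc1)(c1ccccc1)C(C)(C)C)=CC[C@@H]1CCC(C)=C(/C=C/C(C)=C/C[P+](c2ccccc2)(c2ccccc2)c2ccccc2)C1(C)C.[Br-]
F11 | step 27 | bis(tert-butyldiphenylsilyl) ether of 39 | CC(C)=CC[C@H]1CCC(C)=C(/C=C/C(C)=C/C=C/C(C)=C/C=C/C=C(C)/C=C/C=C(C)/C=C/C2=C(C)CC[C@@H](CC=C(CO[Si](c3ccccc3)(c3ccccc3)C(C)(C)C)CO[Si](c3ccccc3)(c3ccccc3)C(C)(C)C)C2(C)C)C1(C)C
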